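**Plan**

- Retrosynthetic cuts, in order: the two ArO–Me bonds; C3–Br (back to a C3 ketone via the alcohol); ring bond C5–C6 (the ring closure); the C4–C5 ethylene unit (from EtMgBr on a lactone carbonyl that becomes C3); the benzylic C=C of a Stobbe adduct, leading to 4-bromo-2,5-dimethoxybenzaldehyde and dimethyl 2,2-dimethylsuccinate.
- Enabling feature: in the cyclohexane ring the bromine-bearing C3 lies β to the ring CH2 C5, and C6 carries the exocyclic CH2. With C3 as a ketone, C3–C4–C5 is a ketone homoenolate (stored as a 1-substituted cyclopropanol) and C6=CH2 is the internal carbon of a terminal alkyne. One redox-neutral isomerisation then closes the only carbocycle and delivers the methylidene group and the C3 carbonyl together.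
- Forward order: Stobbe condensation → asymmetric hydrogenation → γ-lactone → Kulinkovich cyclopropanol → alkyne → ring closure → ketone reduction → bromide → hydroquinone.
- Stereochemistry: C1 from the [Rh(cod)((S,S)-Et-DuPhos)]OTf hydrogenation; C3 from reagent-controlled (R)-Me-CBS reduction followed by SN2 inversion with bromide, which gives the cis (diequatorial) Br/arylmethyl arrangement.

Key step: step 7

**Remarks and assumptions**

- Ring numbering of the target cyclohexane, also used for the open-chain precursors: C1 = CH bearing the arylmethyl group, C2 = CMe2, C3 = CHBr, C4 and C5 = ring CH2 groups, C6 = C(=CH2).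
- Assumption: the facial sense of the Rh/Et-DuPhos reduction of 4 is taken to parallel that of β-aryl itaconate half-esters ((S,S) ligand giving 5). If the mirror-image acid predominates, the (R,R) ligand is used.
- Assumption: 4 is drawn as the Z isomer (aryl away from the quaternary carbon), expected on steric grounds; the alkene is removed in step 2.

**Route**

Step 1
Reactants: 1 4-bromo-2,5-dimethoxybenzaldehyde; 2 dimethyl 2,2-dimethylsuccinate
Product: 4 (Z)-3-[(4-bromo-2,5-dimethoxyphenyl)methylidene]-4-methoxy-2,2-dimethyl-4-oxobutanoic acid, via paraconic lactone ester 3 (not isolated)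
Conditions: KOtBu (1.3 equiv), t-BuOH, 60 °C; then 1 M HCl
Reagents that add atoms: none
Why: Stobbe condensation: the only enolisable CH2 of 2 adds to the aldehyde, the alkoxide lactonises onto the distal ester to give 3, and E1cB opening of 3 frees exactly that hindered carboxyl group while the conjugated ester stays.

Step 2
Reactants: 4
Product: 5 (3R)-3-[(4-bromo-2,5-dimethoxyphenyl)methyl]-4-methoxy-2,2-dimethyl-4-oxobutanoic acid
Conditions: H2 (6 bar), [Rh(cod)((S,S)-Et-DuPhos)]OTf (1 mol %), NaOMe (10 mol %), MeOH, 25 °C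
Reagents that add atoms: none
Why: Rhodium-bisphosphine asymmetric hydrogenation of a Stobbe (β-aryl itaconate type) half-ester, in which the carboxylate chelates rhodium beside the alkene and the C2-symmetric ligand selects the alkene face, should set the stereocentre that becomes ring C1, the aryl bromide being inert to the cationic rhodium catalyst.

Step 3
Reactants: 5
Product: 7 (4R)-4-[(4-bromo-2,5-dimethoxyphenyl)methyl]-3,3-dimethyloxolan-2-one, via hydroxy acid 6 (not isolated)
Conditions: KOH (1.0 equiv), MeOH, evaporate; LiBH4 (2 equiv), THF, 0 → 50 °C; then 2 M HCl, 25 °C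
Reagents that add atoms: none
Why: Chemoselective borohydride reduction of the ester beside the carboxylate salt, then acid-promoted γ-lactonisation (the standard lignan-lactone sequence), should give 7, in which the stereocentre is no longer α to a carbonyl group and cannot epimerise.

Step 4
Reactants: 7
Product: 8 (2R)-2-[(4-bromo-2,5-dimethoxyphenyl)methyl]-3-(1-hydroxycyclopropyl)-3-methylbutan-1-ol
Conditions: EtMgBr (3.5 equiv), Ti(OiPr)4 (1.0 equiv), THF, 0 → 25 °C; then sat. NH4Cl
Reagents that add atoms: ethylmagnesium bromide, CC[Mg]Br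
Why: Kulinkovich cyclopropanation: the titanacyclopropane formed from two equivalents of EtMgBr and Ti(OiPr)4 acts as a 1,2-dicarbanion toward the lactone carbonyl and installs C4 and C5 as the cyclopropane CH2 groups, lactones being reactive substrates and aryl bromides being tolerated.

Step 5
Reactants: 8
Product: 10 (6R)-6-[(4-bromo-2,5-dimethoxyphenyl)methyl]-7,7-dimethyl-4-oxaspiro[2.4]heptan-5-ol, via hydroxy aldehyde 9 (not isolated)
Conditions: SO3·pyridine (2 equiv), DMSO (5 equiv), i-Pr2NEt (3 equiv), CH2Cl2, 0 °C
Reagents that add atoms: none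
Why: Parikh-Doering oxidation should touch only the primary alcohol (activated DMSO cannot oxidise the tertiary cyclopropanol and no one-electron oxidant is present to open the three-membered ring), and aldehyde 9 closes onto the tertiary hydroxyl to lactol 10, which shields the α-stereocentre.

Step 6
Reactants: 10
Product: 11 1-[(3S)-3-[(4-bromo-2,5-dimethoxyphenyl)methyl]-2-methylpent-4-yn-2-yl]cyclopropan-1-ol
Conditions: dimethyl (1-diazo-2-oxopropyl)phosphonate (2 equiv), K2CO3 (3 equiv), MeOH, 0 → 25 °C
Reagents that add atoms: dimethyl (1-diazo-2-oxopropyl)phosphonate, CC(=O)C(=[N+]=[N-])P(=O)(OC)OC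
Why: Seyferth-Gilbert homologation with the Bestmann-Ohira reagent acts on the open aldehyde form 9 that K2CO3/MeOH keeps in equilibrium with 10, the base being too weak to open the cyclopropanol and the hindered α-hydrogen next to the quaternary carbon being expected to keep its configuration.

Step 7
Reactants: 11
Product: 14 (3S)-3-[(4-bromo-2,5-dimethoxyphenyl)methyl]-2,2-dimethyl-4-methylidenecyclohexan-1-one, via cobalt homoenolate 12 (not isolated), via alkenylcobalt species 13 (not isolated)
Conditions: CoBr2 (10 mol %), 1,3-bis(diphenylphosphino)propane (12 mol %), Zn (20 mol %), DABCO (1 equiv), DMSO, 70 °C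
Reagents that add atoms: none
Why: Proposed new method: the monovalent cobalt alkoxide of 11 should undergo strain-driven β-carbon elimination to the homoenolate 12, whose Co–C5 bond adds syn across the tethered terminal alkyne to give 13, and protonation of 13 by the hydroxyl group of a further molecule of 11 releases 14 and regenerates the alkoxide, so that the step is a redox-neutral isomerisation. The closest known reaction type is the cobalt-catalysed intermolecular ring-opening hydroalkylation of internal alkynes with cyclopropanols (β-alkenylation of the derived ketones), and palladium homoenolates from cyclopropanols are likewise known to couple at sp2 carbon, whereas the intramolecular variant with an unactivated terminal alkyne is not established. The six-membered ring closes in the 6-exo-dig mode, C5 bonding to the internal alkyne carbon C6 while cobalt ends on the terminal carbon that becomes the methylidene CH2. No stereocentre is formed, and C1 should stay intact because the carbon nucleophile remains metal-bound, whereas a free β-keto radical at C5 would be prone to a 1,5-hydrogen shift from the propargylic C1–H. The step needs exo over 7-endo insertion and insertion over β-hydride elimination or simple protonation of 12; the syn four-centre insertion geometry, the gem-dimethyl group at C2 that folds the chain, and the absence of any proton source stronger than the cyclopropanol should secure this, and the enone formed by β-hydride elimination can re-enter through hydrometalation of the alkyne and conjugate addition to the same product. The aryl bromide is expected to survive because only a substoichiometric amount of zinc is present to generate the monovalent cobalt.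

Step 8
Reactants: 14
Product: 15 (1S,3S)-3-[(4-bromo-2,5-dimethoxyphenyl)methyl]-2,2-dimethyl-4-methylidenecyclohexan-1-ol
Conditions: (R)-Me-CBS oxazaborolidine (20 mol %), catecholborane (1.5 equiv), toluene, −78 → −40 °C; then MeOH, H2O
Reagents that add atoms: none
Why: Corey-Bakshi-Shibata reduction under reagent control: the ketone binds with the quaternary C2 side as the large group, so the (R)-catalyst should deliver hydride to give the (1S) alcohol with OH trans to the arylmethyl group, and catecholborane at low temperature leaves the 1,1-disubstituted alkene alone.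

Step 9
Reactants: 15
Product: 17 1-bromo-4-{[(1S,3R)-3-bromo-2,2-dimethyl-6-methylidenecyclohexyl]methyl}-2,5-dimethoxybenzene, via alkoxyphosphonium bromide 16 (not isolated)
Conditions: CBr4 (2 equiv), PPh3 (2 equiv), toluene, 0 → 60 °C
Reagents that add atoms: carbon tetrabromide, BrC(Br)(Br)Br
Why: Appel reaction: bromide displaces the alkoxyphosphonium group of 16 by SN2 with inversion, turning the axial C3–O bond into the equatorial C3–Br bond cis to the arylmethyl group, under neutral conditions that spare the exocyclic alkene.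

Step 10
Reactants: 17
Product: 19 cyclocymopol (2-bromo-5-{[(1S,3R)-3-bromo-2,2-dimethyl-6-methylidenecyclohexyl]methyl}benzene-1,4-diol), via bromoquinone 18 (not isolated)
Conditions: (NH4)2Ce(NO3)6 (2.5 equiv), MeCN/H2O, 0 °C; then Na2S2O4, H2O/EtOAc, 25 °C
Reagents that add atoms: water, O
Why: Oxidative demethylation of the para-dimethoxyarene by (NH4)2Ce(NO3)6 (water supplies the quinone oxygen atoms) and dithionite reduction of 18 should give the hydroquinone without acid, which avoids addition of the phenol to the exocyclic alkene and leaves both C–Br bonds intact.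

**Compound list**

1 | 4-bromo-2,5-dimethoxybenzaldehyde | O=Cc1cc(OC)c(Br)cc1OC | starting material
2 | dimethyl 2,2-dimethylsuccinate | COC(=O)CC(C)(C)C(=O)OC | starting material
3 | methyl 2-(4-bromo-2,5-dimethoxyphenyl)-4,4-dimethyl-5-oxooxolane-3-carboxylate (stereoisomer mixture) | COC(=O)C1C(c2cc(OC)c(Br)cc2OC)OC(=O)C1(C)C | intermediate, not isolated
4 | (Z)-3-[(4-bromo-2,5-dimethoxyphenyl)methylidene]-4-methoxy-2,2-dimethyl-4-oxobutanoic acid | COC(=O)/C(=C\c1cc(OC)c(Br)cc1OC)C(C)(C)C(=O)O | intermediate
5 | (3R)-3-[(4-bromo-2,5-dimethoxyphenyl)methyl]-4-methoxy-2,2-dimethyl-4-oxobutanoic acid | COC(=O)[C@H](Cc1cc(OC)c(Br)cc1OC)C(C)(C)C(=O)O | intermediate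
6 | (3R)-3-[(4-bromo-2,5-dimethoxyphenyl)methyl]-4-hydroxy-2,2-dimethylbutanoic acid | OC[C@H](Cc1cc(OC)c(Br)cc1OC)C(C)(C)C(=O)O | intermediate, not isolated
7 | (4R)-4-[(4-bromo-2,5-dimethoxyphenyl)methyl]-3,3-dimethyloxolan-2-one | CC1(C)C(=O)OC[C@@H]1Cc1cc(OC)c(Br)cc1OC | intermediate
8 | (2R)-2-[(4-bromo-2,5-dimethoxyphenyl)methyl]-3-(1-hydroxycyclopropyl)-3-methylbutan-1-ol | OC[C@H](Cc1cc(OC)c(Br)cc1OC)C(C)(C)C1(O)CC1 | intermediate
9 | (2R)-2-[(4-bromo-2,5-dimethoxyphenyl)methyl]-3-(1-hydroxycyclopropyl)-3-methylbutanal | O=C[C@H](Cc1cc(OC)c(Br)cc1OC)C(C)(C)C1(O)CC1 | intermediate, not isolated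
10 | (6R)-6-[(4-bromo-2,5-dimethoxyphenyl)methyl]-7,7-dimethyl-4-oxaspiro[2.4]heptan-5-ol (both configurations at C5) | OC1OC2(CC2)C(C)(C)[C@H]1Cc1cc(OC)c(Br)cc1OC | intermediate
11 | 1-[(3S)-3-[(4-bromo-2,5-dimethoxyphenyl)methyl]-2-methylpent-4-yn-2-yl]cyclopropan-1-ol | C#C[C@H](Cc1cc(OC)c(Br)cc1OC)C(C)(C)C1(O)CC1 | intermediate
12 | cobalt homoenolate: [(5S)-5-[(4-bromo-2,5-dimethoxyphenyl)methyl]-4,4-dimethyl-3-oxohept-6-yn-1-yl]cobalt (diphosphine on cobalt not drawn) | [Co]CCC(=O)C(C)(C)[C@H](C#C)Cc1cc(OC)c(Br)cc1OC | intermediate, not isolated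
13 | alkenylcobalt species: {[(2R)-2-[(4-bromo-2,5-dimethoxyphenyl)methyl]-3,3-dimethyl-4-oxocyclohexylidene]methyl}cobalt, cobalt cis to ring C5 (diphosphine not drawn) | O=C1CC/C(=C\[Co])[C@H](Cc2cc(OC)c(Br)cc2OC)C1(C)C | intermediate, not isolated
14 | (3S)-3-[(4-bromo-2,5-dimethoxyphenyl)methyl]-2,2-dimethyl-4-methylidenecyclohexan-1-one | C=C1CCC(=O)C(C)(C)[C@H]1Cc1cc(OC)c(Br)cc1OC | intermediate
15 | (1S,3S)-3-[(4-bromo-2,5-dimethoxyphenyl)methyl]-2,2-dimethyl-4-methylidenecyclohexan-1-ol | C=C1CC[C@H](O)C(C)(C)[C@H]1Cc1cc(OC)c(Br)cc1OC | intermediate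
16 | {[(1S,3S)-3-[(4-bromo-2,5-dimethoxyphenyl)methyl]-2,2-dimethyl-4-methylidenecyclohexyl]oxy}triphenylphosphonium bromide | C=C1CC[C@H](O[P+](c2ccccc2)(c2ccccc2)c2ccccc2)C(C)(C)[C@H]1Cc1cc(OC)c(Br)cc1OC.[Br-] | intermediate, not isolated
17 | 1-bromo-4-{[(1S,3R)-3-bromo-2,2-dimethyl-6-methylidenecyclohexyl]methyl}-2,5-dimethoxybenzene | C=C1CC[C@@H](Br)C(C)(C)[C@H]1Cc1cc(OC)c(Br)cc1OC | intermediate
18 | 2-bromo-5-{[(1S,3R)-3-bromo-2,2-dimethyl-6-methylidenecyclohexyl]methyl}cyclohexa-2,5-diene-1,4-dione | C=C1CC[C@@H](Br)C(C)(C)[C@H]1CC1=CC(=O)C(Br)=CC1=O | intermediate, not isolated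
19 | cyclocymopol, 2-bromo-5-{[(1S,3R)-3-bromo-2,2-dimethyl-6-methylidenecyclohexyl]methyl}benzene-1,4-diol | C=C1CC[C@@H](Br)C(C)(C)[C@H]1Cc1cc(O)c(Br)cc1O | target

**Step count**

Total steps: 10. Longest linear sequence: 10 (from 1 and 2).

**Steps most likely to fail**

1. Step 7. The homoenolate may be protonated or lose a β-hydride before it inserts, which would leave an open-chain ethyl or vinyl ketone. Cobalt may also oligomerise the terminal alkyne, a cobalt hydride may move the exocyclic double bond into the ring, or the aryl bromide may be reduced. Fallback with known reactions, from 11 back to 14: aerobic oxidative ring opening of the cyclopropanol with Pd(OAc)2 (10 mol %), pyridine and O2 in toluene at 60 °C should give the vinyl ketone (5S)-5-[(4-bromo-2,5-dimethoxyphenyl)methyl]-4,4-dimethylhept-1-en-6-yn-3-one F1. Slow addition of Bu3SnH with AIBN in benzene at 80 °C (high dilution) then adds a stannyl radical to the alkyne terminus, and the vinyl radical at C6 closes 6-endo-trig onto the unsubstituted enone carbon C5 (a tin-mediated enyne radical cyclisation forming the same C5–C6 bond), giving the vinylstannane (3R)-3-[(4-bromo-2,5-dimethoxyphenyl)methyl]-2,2-dimethyl-4-[(tributylstannyl)methylidene]cyclohexan-1-one F2. Protodestannylation with HCl in CH2Cl2 at 0 °C returns to 14.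

2. Step 9. At the neopentyl C3 the alkoxyphosphonium ion may undergo E2 elimination toward C4 or a methyl shift from C2 instead of substitution. Fallback from 15 back to 17: Tf2O and pyridine in CH2Cl2 at −78 °C give the isolated sulfonate (1S,3S)-3-[(4-bromo-2,5-dimethoxyphenyl)methyl]-2,2-dimethyl-4-methylidenecyclohexyl trifluoromethanesulfonate F3, which is displaced with Bu4NBr in toluene at −40 → 0 °C. This separates activation from displacement and uses a far better leaving group with a soluble bromide at low temperature.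

3. Step 2. The hindered trisubstituted alkene next to the quaternary carbon may reduce slowly or with poor face selection. Fallback by auxiliary control, from 1 back to 7:
   - NaBH4 in MeOH gives (4-bromo-2,5-dimethoxyphenyl)methanol F4, and PBr3 in CH2Cl2 gives 1-bromo-4-(bromomethyl)-2,5-dimethoxybenzene F5.
   - Lithiated (R)-4-benzyl-1,3-oxazolidin-2-one opens 2,2-dimethylsuccinic anhydride at the less hindered carbonyl to give 4-[(4R)-4-benzyl-2-oxo-1,3-oxazolidin-3-yl]-2,2-dimethyl-4-oxobutanoic acid F6. MeI and K2CO3 in DMF give its methyl ester, methyl 4-[(4R)-4-benzyl-2-oxo-1,3-oxazolidin-3-yl]-2,2-dimethyl-4-oxobutanoate F7.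
   - The sodium enolate of F7 (NaHMDS, THF, −78 °C) is alkylated with F5 on the face away from the auxiliary benzyl group to give methyl (3R)-4-[(4R)-4-benzyl-2-oxo-1,3-oxazolidin-3-yl]-3-[(4-bromo-2,5-dimethoxyphenyl)methyl]-2,2-dimethyl-4-oxobutanoate F8.
   - LiBH4 in THF/MeOH followed by TsOH cleaves the auxiliary and lactonises to 7.

**Further compounds**

F1 | step 7 | (5S)-5-[(4-bromo-2,5-dimethoxyphenyl)methyl]-4,4-dimethylhept-1-en-6-yn-3-one | C=CC(=O)C(C)(C)[C@H](C#C)Cc1cc(OC)c(Br)cc1OC
F2 | step 7 | (3R)-3-[(4-bromo-2,5-dimethoxyphenyl)methyl]-2,2-dimethyl-4-[(tributylstannyl)methylidene]cyclohexan-1-one | CCCC[Sn](CCCC)(CCCC)C=C1CCC(=O)C(C)(C)[C@H]1Cc1cc(OC)c(Br)cc1OC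
F3 | step 9 | (1S,3S)-3-[(4-bromo-2,5-dimethoxyphenyl)methyl]-2,2-dimethyl-4-methylidenecyclohexyl trifluoromethanesulfonate | C=C1CC[C@H](OS(=O)(=O)C(F)(F)F)C(C)(C)[C@H]1Cc1cc(OC)c(Br)cc1OC
F4 | step 2 | (4-bromo-2,5-dimethoxyphenyl)methanol | OCc1cc(OC)c(Br)cc1OC
F5 | step 2 | 1-bromo-4-(bromomethyl)-2,5-dimethoxybenzene | BrCc1cc(OC)c(Br)cc1OC
F6 | step 2 | 4-[(4R)-4-benzyl-2-oxo-1,3-oxazolidin-3-yl]-2,2-dimethyl-4-oxobutanoic acid | CC(C)(CC(=O)N1C(=O)OC[C@H]1Cc1ccccc1)C(=O)O
F7 | step 2 | methyl 4-[(4R)-4-benzyl-2-oxo-1,3-oxazolidin-3-yl]-2,2-dimethyl-4-oxobutanoate | COC(=O)C(C)(C)CC(=O)N1C(=O)OC[C@H]1Cc1ccccc1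
F8 | step 2 | methyl (3R)-4-[(4R)-4-benzyl-2-oxo-1,3-oxazolidin-3-yl]-3-[(4-bromo-2,5-dimethoxyphenyl)methyl]-2,2-dimethyl-4-oxobutanoate | COC(=O)C(C)(C)[C@@H](Cc1cc(OC)c(Br)cc1OC)C(=O)N1C(=O)OC[C@H]1Cc1ccccc1
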